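**Assumption:** one-pot or telescoped operations that give a single isolated product (steps 3 and 10) are counted as one step. This route is a paper design; none of it has been run.

## Retrosynthetic overview

1. Target 15 ⇒ tetra-MOM flavanone 14 (global acetal hydrolysis). The pyranone ring is formed last, by intramolecular Mitsunobu C2–O1 closure with inversion from the (R)-β-hydroxy ketone 13.
2. 13 ⇒ C4–C4a disconnection: aryllithium from A-ring arene 7 (30 heavy atoms) plus B-ring (R)-β-hydroxy Weinreb amide 12 (23 heavy atoms), joined late.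
3. 7 ⇒ resorcinol: MOM protection, two directed-metalation prenylations, and an Ir C–H borylation/oxidation that adds the third oxygen. That oxygen is masked as an ethoxyethyl (EE) ether so it alone is freed for ring closure.
4. 12 ⇒ resorcinol: meta C–H borylation, oxidative carbonylation, Claisen condensation with N-methoxy-N-methylacetamide, and Noyori transfer hydrogenation, which sets the only stereocentre.
5. Ring order: both benzene rings come intact from resorcinol; the heterocycle closes in step 11.

## Route

**Step 1**
Reactants: 1, resorcinol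
Product: 2, 1,3-bis(methoxymethoxy)benzene
Conditions: MOMCl (2.5 eq), i-Pr2NEt, CH2Cl2, 0 °C → rt
Reagents that add atoms: chloromethyl methyl ether, COCCl
Why: Williamson-type O-alkylation of both phenols; the MOM groups serve later as ortho-metalation directors and as acid-removable protection.

**Step 2**
Reactants: 2; 3, prenyl bromide
Product: 4, 1,3-bis(methoxymethoxy)-2-(3-methylbut-2-en-1-yl)benzene
Conditions: n-BuLi, TMEDA, THF, 0 °C; CuBr·SMe2, then 3, −78 °C → rt
Reagents that add atoms: prenyl bromide (3), CC(C)=CCBr
Why: Directed ortho-metalation at C2, doubly activated by the two flanking OMOM groups, then Cu-assisted SN2 allylation gives the linear prenyl arene.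

**Step 3**
Reactants: 4
Product: 5, 3,5-bis(methoxymethoxy)-4-(3-methylbut-2-en-1-yl)phenol
Conditions: [Ir(OMe)(cod)]2 (1.5 mol %), dtbpy, B2pin2, THF, 60 °C; then 30 % H2O2, aq NaOH, THF, 0 °C (one pot; the aryl–Bpin is not isolated)
Reagents that add atoms: hydrogen peroxide, OO (supplies the phenolic O; B2pin2 is transient)
Why: Sterically controlled Ir-catalysed C–H borylation occurs only at C5, the sole position not ortho to a substituent; basic peroxide oxidises C–B to C–OH without touching the trisubstituted alkene.

**Step 4**
Reactants: 5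
Product: 6, 1-(1-ethoxyethoxy)-3,5-bis(methoxymethoxy)-4-(3-methylbut-2-en-1-yl)benzene (racemic at the acetal carbon; irrelevant)
Conditions: ethyl vinyl ether, PPTS (cat.), CH2Cl2, 0 °C → rt
Reagents that add atoms: ethyl vinyl ether, C=COCC
Why: Acid-catalysed acetalisation; EE is a metalation director like MOM but far more acid-labile, so this oxygen can be unmasked selectively later.

**Step 5**
Reactants: 6; 3, prenyl bromide
Product: 7, 1-(1-ethoxyethoxy)-3,5-bis(methoxymethoxy)-2,4-bis(3-methylbut-2-en-1-yl)benzene
Conditions: n-BuLi, TMEDA, THF, 0 °C; CuBr·SMe2, then 3, −78 °C → rt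
Reagents that add atoms: prenyl bromide (3), CC(C)=CCBr
Why: Directed ortho-metalation/allylation; the two remaining ring hydrogens are equivalent (each between OEE and OMOM), so only one product is possible.

**Step 6**
Reactants: 2
Product: 8, 2-[3,5-bis(methoxymethoxy)phenyl]-4,4,5,5-tetramethyl-1,3,2-dioxaborolane
Conditions: [Ir(OMe)(cod)]2 (1.5 mol %), dtbpy, B2pin2, THF, 80 °C
Reagents that add atoms: bis(pinacolato)diboron, CC1(C)OB(OC1(C)C)B1OC(C)(C)C(C)(C)O1
Why: Ir-catalysed C–H borylation of a 1,3-disubstituted arene goes to the mutually meta C5 position, which ortho-lithiation cannot reach.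

**Step 7**
Reactants: 8
Product: 9, methyl 3,5-bis(methoxymethoxy)benzoate
Conditions: Pd(OAc)2 (5 mol %), PPh3, p-benzoquinone, CO (1 atm), MeOH, rt
Reagents that add atoms: carbon monoxide, [C-]#[O+]; methanol, CO
Why: Pd(II)-catalysed oxidative alkoxycarbonylation of the arylboronate (transmetalation, CO insertion, methanolysis) under neutral conditions that leave the MOM ethers intact.

**Step 8**
Reactants: 9; 10, N-methoxy-N-methylacetamide
Product: 11, 3-[3,5-bis(methoxymethoxy)phenyl]-N-methoxy-N-methyl-3-oxopropanamide
Conditions: 10 (2.5 eq), LDA (2.5 eq), THF, −78 °C; then 9, −78 → −20 °C; AcOH quench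
Reagents that add atoms: N-methoxy-N-methylacetamide (10), CC(=O)N(C)OC
Why: Crossed Claisen condensation of the amide lithium enolate with the non-enolisable aryl ester; the second equivalent of enolate deprotonates the β-keto amide and drives it to completion.

**Step 9**
Reactants: 11
Product: 12, (3R)-3-[3,5-bis(methoxymethoxy)phenyl]-3-hydroxy-N-methoxy-N-methylpropanamide
Conditions: RuCl[(R,R)-TsDPEN](p-cymene) (1 mol %), HCO2H/Et3N (5:2), CH2Cl2, 30 °C
Reagents that add atoms: none
Why: Noyori asymmetric transfer hydrogenation of the aryl ketone; the (R,R) catalyst delivers hydride to give the (R) benzylic alcohol, as it does for aryl alkyl ketones. This sets the only stereocentre.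

**Step 10**
Reactants: 7; 12
Product: 13, (3R)-3-[3,5-bis(methoxymethoxy)phenyl]-3-hydroxy-1-[2-hydroxy-4,6-bis(methoxymethoxy)-3,5-bis(3-methylbut-2-en-1-yl)phenyl]propan-1-one
Conditions: 7 (1.25 eq), n-BuLi (1.2 eq), TMEDA, THF, 0 °C; add at −78 °C to 12 pre-treated with i-PrMgCl (1.0 eq, THF, −40 °C); warm to 0 °C; aq NH4Cl; then PPTS, MeOH, rt
Reagents that add atoms: none
Why: Directed ortho-metalation at the last ring C–H, then Weinreb ketone synthesis; the stable chelated tetrahedral intermediate prevents over-addition, and the carbinol travels as its magnesium alkoxide untouched. The PPTS work-up removes only the EE acetal, freeing the one phenol next to the new ketone.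

**Step 11**
Reactants: 13
Product: 14, (2S)-2-[3,5-bis(methoxymethoxy)phenyl]-5,7-bis(methoxymethoxy)-6,8-bis(3-methylbut-2-en-1-yl)chroman-4-one
Conditions: PPh3 (1.5 eq), DIAD (1.5 eq), THF (0.02 M), 0 °C → rt
Reagents that add atoms: none
Why: Intramolecular Mitsunobu etherification; the ortho phenol displaces the activated benzylic alcohol by 6-exo SN2 with clean inversion, so (3R) becomes (2S) (CIP priorities O > aryl > CH2 > H are unchanged).

**Step 12**
Reactants: 14
Product: 15, (2S)-2-(3,5-dihydroxyphenyl)-5,7-dihydroxy-6,8-bis(3-methylbut-2-en-1-yl)chroman-4-one (CID 26213315)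
Conditions: 3 M aq HCl/MeOH (1:5), 40 °C, under Ar, stopped at full conversion
Reagents that add atoms: none
Why: Acid-catalysed acetal hydrolysis removes all four MOM groups; mild acid does not open the flavanone ring (racemisation is base-mediated) and is gentle enough to avoid prenyl-to-chroman cyclisation.

## Compound list

| No. | Name | SMILES | Role |
|---|---|---|---|
| 1 | resorcinol | Oc1cccc(O)c1 | starting material |
| 2 | 1,3-bis(methoxymethoxy)benzene | COCOc1cccc(OCOC)c1 | intermediate (shared) |
| 3 | prenyl bromide | CC(C)=CCBr | starting material |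
| 4 | 1,3-bis(methoxymethoxy)-2-prenylbenzene | COCOc1cccc(OCOC)c1CC=C(C)C | intermediate |
| 5 | 3,5-bis(methoxymethoxy)-4-prenylphenol | COCOc1cc(O)cc(OCOC)c1CC=C(C)C | intermediate |
| 6 | 1-(1-ethoxyethoxy)-3,5-bis(methoxymethoxy)-4-prenylbenzene | CCOC(C)Oc1cc(OCOC)c(CC=C(C)C)c(OCOC)c1 | intermediate |
| 7 | 1-(1-ethoxyethoxy)-3,5-bis(methoxymethoxy)-2,4-diprenylbenzene | CCOC(C)Oc1cc(OCOC)c(CC=C(C)C)c(OCOC)c1CC=C(C)C | intermediate (A fragment) |
| 8 | 2-[3,5-bis(methoxymethoxy)phenyl]-4,4,5,5-tetramethyl-1,3,2-dioxaborolane | COCOc1cc(OCOC)cc(B2OC(C)(C)C(C)(C)O2)c1 | intermediate |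
| 9 | methyl 3,5-bis(methoxymethoxy)benzoate | COCOc1cc(OCOC)cc(C(=O)OC)c1 | intermediate |
| 10 | N-methoxy-N-methylacetamide | CC(=O)N(C)OC | starting material |
| 11 | 3-[3,5-bis(methoxymethoxy)phenyl]-N-methoxy-N-methyl-3-oxopropanamide | COCOc1cc(OCOC)cc(C(=O)CC(=O)N(C)OC)c1 | intermediate |
| 12 | (3R)-3-[3,5-bis(methoxymethoxy)phenyl]-3-hydroxy-N-methoxy-N-methylpropanamide | COCOc1cc(OCOC)cc([C@H](O)CC(=O)N(C)OC)c1 | intermediate (B fragment) |
| 13 | (3R)-β-hydroxy ketone (name in step 10) | COCOc1cc(OCOC)cc([C@H](O)CC(=O)c2c(O)c(CC=C(C)C)c(OCOC)c(CC=C(C)C)c2OCOC)c1 | intermediate |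
| 14 | (2S)-tetra-MOM flavanone (name in step 11) | CC(C)=CCc1c(OCOC)c(CC=C(C)C)c2c(c1OCOC)C(=O)C[C@@H](c1cc(OCOC)cc(OCOC)c1)O2 | intermediate |
| 15 | (2S)-2-(3,5-dihydroxyphenyl)-5,7-dihydroxy-6,8-diprenylchroman-4-one | CC(C)=CCc1c(O)c(CC=C(C)C)c2c(c1O)C(=O)C[C@@H](c1cc(O)cc(O)c1)O2 | target |

## Step count

- Total steps: 12.
- Longest linear sequence: 8 (steps 1 → 2 → 3 → 4 → 5 → 10 → 11 → 12; the B branch 1 → 6 → 7 → 8 → 9 → 10 → 11 → 12 is the same length).

## Three steps most likely to fail

1. **Step 10** (hindered aryllithium plus hydroxy Weinreb amide; competing deprotonation at the prenyl CH2 or of the amide). Fallback: change the bond formed. Quench lithiated 7 with N-methoxy-N-methylacetamide to give the A-ring methyl ketone, reduce ester 9 to the aldehyde, and join them by a reagent-controlled Ipc2BCl boron aldol that builds the C2–C3 bond and the (R)-carbinol together. Then continue with the same ring closure.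
2. **Step 11** (Mitsunobu on a β-hydroxy ketone; E1cB elimination to the chalcone would erode ee). Fallback: drop the SN2 closure. Convert the A-ring methyl ketone to the 5,7-bis(MOM)-6,8-diprenylchromone (DMF-DMA, then mild acid) and add boronate 8 by Rh(I)/chiral-diene or Pd/PyOx enantioselective conjugate addition, which creates the C2 stereocentre directly.
3. **Step 3** (Ir borylation with the prenyl alkene present; possible alkene hydroboration or isomerisation). Fallback: add the third oxygen before any alkene exists. Borylate/oxidise 2 to 3,5-bis(methoxymethoxy)phenol, cap it as MOM, and do both prenylations on the C3-symmetric 1,3,5-tris(methoxymethoxy)benzene. After the coupling, free one carbonyl-flanking OMOM by chelation-assisted cleavage (MgBr2·OEt2); this costs one extra linear step.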